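**Plan**

- Retrosynthesis, in order: the two O–benzyl bonds that protect the 5- and 7-OH; then the C5′–C6′ bond of the tridecyl chain, each end traced back to a carboxylic acid one carbon longer; then O1–C2 and C2–C3 of the pyran-4-one ring.
- Forward: the benzene ring is bought as a phloroacetophenone dibenzyl ether. The pyran-4-one ring is closed on it with a pimelic half-ester by Baker–Venkataraman acyl transfer (C2–C3) and acid cyclodehydration (O1–C2); this brings in C2, C1′–C5′ and a sacrificial carboxyl carbon. The chain is then completed with the octyl residue of nonanoic acid, and the benzyl ethers come off last.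
- Enabling feature: C5′ and C6′ are unbranched methylenes deep in the saturated chain, five and six atoms from C2 of the pyranone and remote from every heteroatom. Both are therefore plain primary-radical sites of like polarity, and a nickel-electrocatalysed doubly decarboxylative coupling of two N-acyloxyphthalimides unites them while expelling both helper carbons as CO2.
- A reductive union is chosen over an anodic (Kolbe) one because the electron-rich phloroglucinol ring of the chromone would be at risk at the anode.
- Stereochemistry: the target has no stereocentre and no stereogenic double bond, so nothing has to be controlled.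

Key step: step 6

Remark: 1 and 2 are taken as commercial (1 is otherwise made from 2,4,6-trihydroxyacetophenone with BnBr/K2CO3, 2 from monoethyl pimelate with oxalyl chloride). Chain carbons are numbered C1′ (on C2 of the chromone) to C13′.

**Route**

Step 1
Reactants: 1 1-[2,4-bis(benzyloxy)-6-hydroxyphenyl]ethan-1-one; 2 ethyl 7-chloro-7-oxoheptanoate
Product: 3 2-acetyl-3,5-bis(benzyloxy)phenyl ethyl heptanedioate
Conditions: Et3N, DMAP (cat.), CH2Cl2, 0 °C → rt
Reagents that add atoms: none
Why: DMAP-catalysed O-acylation of the chelated phenol by the acid chloride end of 2, which is far more electrophilic than its ethyl ester end.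

Step 2
Reactants: 3 2-acetyl-3,5-bis(benzyloxy)phenyl ethyl heptanedioate
Product: 5 ethyl 6-[5,7-bis(benzyloxy)-4-oxo-4H-chromen-2-yl]hexanoate, via 1,3-diketone 4 (not isolated)
Conditions: KOtBu (2.2 equiv), THF, 0 °C → rt; aq. HCl quench; then conc. HCl (cat.), EtOH, 70 °C
Reagents that add atoms: none
Why: Baker–Venkataraman rearrangement, in which the ketone enolate attacks the neighbouring aryl ester carbonyl through a six-membered transition state to give 4 (C2–C3), followed by acid-catalysed addition of the phenol OH to the chain ketone and loss of water (O1–C2); ethanol as solvent keeps the ethyl ester, and the benzyl ethers tolerate catalytic acid.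

Step 3
Reactants: 5 ethyl 6-[5,7-bis(benzyloxy)-4-oxo-4H-chromen-2-yl]hexanoate
Product: 6 6-[5,7-bis(benzyloxy)-4-oxo-4H-chromen-2-yl]hexanoic acid
Conditions: LiOH·H2O (2 equiv), THF/H2O, 0 °C → rt; then 1 M HCl to pH 2
Reagents that add atoms: lithium hydroxide, [Li+].[OH-]
Why: saponification of the primary ethyl ester should be much faster than hydroxide attack at C2 of the 2-alkyl-5,7-dialkoxy pyranone, and the acidic work-up would re-close any ring-opened material.

Step 4
Reactants: 6 6-[5,7-bis(benzyloxy)-4-oxo-4H-chromen-2-yl]hexanoic acid; 7 N-hydroxyphthalimide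
Product: 8 1,3-dioxoisoindolin-2-yl 6-[5,7-bis(benzyloxy)-4-oxo-4H-chromen-2-yl]hexanoate
Conditions: DIC, DMAP (cat.), CH2Cl2, rt
Reagents that add atoms: none
Why: carbodiimide (Steglich-type) esterification of a primary acid with N-hydroxyphthalimide gives the redox-active ester without touching the chromone or the benzyl ethers.

Step 5
Reactants: 9 nonanoic acid; 7 N-hydroxyphthalimide
Product: 10 1,3-dioxoisoindolin-2-yl nonanoate
Conditions: DIC, DMAP (cat.), CH2Cl2, rt
Reagents that add atoms: none
Why: the same carbodiimide esterification, here on a simple fatty acid.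

Step 6
Reactants: 8 1,3-dioxoisoindolin-2-yl 6-[5,7-bis(benzyloxy)-4-oxo-4H-chromen-2-yl]hexanoate; 10 1,3-dioxoisoindolin-2-yl nonanoate (3 equiv)
Product: 11 5,7-bis(benzyloxy)-2-tridecyl-4H-chromen-4-one
Conditions: NiCl2·6H2O (cat.), 2,2′:6′,2″-terpyridine (cat.), AgNO3 (cat.), NMP, Mg anode/RVC cathode, constant current, rt; aq. HCl work-up
Reagents that add atoms: none
Why: Nickel-electrocatalysed doubly decarboxylative C(sp3)–C(sp3) cross-coupling of two N-acyloxyphthalimides, a known reaction type for pairs of primary alkyl esters and the reductive counterpart of a mixed Kolbe electrolysis: single-electron reduction of each ester by low-valent nickel at the silver-coated cathode, N–O cleavage and loss of CO2 give the primary C5′ radical from 8 and the octyl radical (C6′) from 10. Capture of one radical by nickel, capture of the second and reductive elimination from the dialkylnickel intermediate form the C5′–C6′ bond, with magnesium from the anode supplying the two electrons. No ring is closed and no stereocentre is formed. The selectivity needed is cross- over homo-coupling of two radicals of the same kind, which nothing in the substrate can secure; it is enforced by the three-fold excess of the cheap ester 10, whose homodimer hexadecane is non-polar and should be easy to remove. Chemoselectivity rests on the substrate: the N-acyloxyphthalimide is reduced well before the 5,7-dialkoxychromone, the reductive medium spares the electron-rich benzene ring, and the C5′ radical is five methylenes away from a fully substituted vinylogous-ester C2, so 6-exo attack on the pyranone should be slower than capture by nickel.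

Step 7
Reactants: 11 5,7-bis(benzyloxy)-2-tridecyl-4H-chromen-4-one
Product: 12 5,7-dihydroxy-2-tridecyl-4H-chromen-4-one
Conditions: H2 (1 atm), 10% Pd/C, EtOAc/MeOH, rt
Reagents that add atoms: none
Why: catalytic hydrogenolysis of the two aryl benzyl ethers, which should be faster than hydrogenation of the electron-rich trisubstituted C2=C3 bond of the pyranone if the reaction is stopped at full conversion.

**Compound list**

1 | 1-[2,4-bis(benzyloxy)-6-hydroxyphenyl]ethan-1-one | CC(=O)c1c(O)cc(OCc2ccccc2)cc1OCc1ccccc1 | starting material
2 | ethyl 7-chloro-7-oxoheptanoate | CCOC(=O)CCCCCC(=O)Cl | starting material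
3 | 2-acetyl-3,5-bis(benzyloxy)phenyl ethyl heptanedioate | CCOC(=O)CCCCCC(=O)Oc1cc(OCc2ccccc2)cc(OCc2ccccc2)c1C(C)=O | intermediate
4 | ethyl 9-[2,4-bis(benzyloxy)-6-hydroxyphenyl]-7,9-dioxononanoate (forms in the flask in step 2) | CCOC(=O)CCCCCC(=O)CC(=O)c1c(O)cc(OCc2ccccc2)cc1OCc1ccccc1 | intermediate
5 | ethyl 6-[5,7-bis(benzyloxy)-4-oxo-4H-chromen-2-yl]hexanoate | CCOC(=O)CCCCCc1cc(=O)c2c(OCc3ccccc3)cc(OCc3ccccc3)cc2o1 | intermediate
6 | 6-[5,7-bis(benzyloxy)-4-oxo-4H-chromen-2-yl]hexanoic acid | OC(=O)CCCCCc1cc(=O)c2c(OCc3ccccc3)cc(OCc3ccccc3)cc2o1 | intermediate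
7 | N-hydroxyphthalimide | O=C1c2ccccc2C(=O)N1O | starting material
8 | 1,3-dioxoisoindolin-2-yl 6-[5,7-bis(benzyloxy)-4-oxo-4H-chromen-2-yl]hexanoate | O=C(CCCCCc1cc(=O)c2c(OCc3ccccc3)cc(OCc3ccccc3)cc2o1)ON1C(=O)c2ccccc2C1=O | intermediate
9 | nonanoic acid | CCCCCCCCC(=O)O | starting material
10 | 1,3-dioxoisoindolin-2-yl nonanoate | CCCCCCCCC(=O)ON1C(=O)c2ccccc2C1=O | intermediate
11 | 5,7-bis(benzyloxy)-2-tridecyl-4H-chromen-4-one | CCCCCCCCCCCCCc1cc(=O)c2c(OCc3ccccc3)cc(OCc3ccccc3)cc2o1 | intermediate
12 | 5,7-dihydroxy-2-tridecyl-4H-chromen-4-one | CCCCCCCCCCCCCc1cc(=O)c2c(O)cc(O)cc2o1 | target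

**Count**

Total steps: 7. Longest linear sequence: 6 (steps 1, 2, 3, 4, 6, 7).

**Steps most likely to fail**

1. Step 6. Homocoupling of each ester may outrun the cross-coupling, the C5′ radical may be reduced to the C–H compound or attack C2 of the pyranone in a 6-exo mode, or the pyranone may be reduced at the cathode. Fallback, setting out from 1 and returning at 11, with no free radical at C5′: 1 is acylated with 6-bromohexanoyl chloride (Et3N, DMAP, CH2Cl2) to 2-acetyl-3,5-bis(benzyloxy)phenyl 6-bromohexanoate F1. LiHMDS (THF, −78 → 0 °C, aq. HCl quench) should transfer the acyl group to give 1-[2,4-bis(benzyloxy)-6-hydroxyphenyl]-8-bromooctane-1,3-dione F2 without elimination of the primary bromide. p-TsOH (cat.) in toluene at 80 °C should close this to 5,7-bis(benzyloxy)-2-(5-bromopentyl)-4H-chromen-4-one F3. Oct-1-ene is hydroborated with 9-BBN (THF, rt) to 9-octyl-9-borabicyclo[3.3.1]nonane F4, which is joined to F3 in an alkyl–alkyl Suzuki–Miyaura coupling (Pd(OAc)2, PCy3, K3PO4·H2O, THF, rt) to give 11.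

2. Step 2. Base may reach the pimelate chain, so that Dieckmann-type closure of the chain ester enolate onto the aryl ester carbonyl, or expulsion of the phenoxide by ketene formation, competes with the acyl transfer. Fallback, setting out from 1 and 2 and returning at 5: the dilithium phenoxide–enolate of 1 is formed first (LiHMDS, 3 equiv, THF, −78 °C) and then C-acylated directly with 2 at −78 °C. The C2–C3 bond is thus made by intermolecular acylation of a preformed ketone enolate with the fast acid chloride, not by transfer within 3, and the chain ester meets no free alkoxide. The resulting 4 is cyclised to 5 with HCl in EtOH as before; no compound outside the list is made (F0).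

3. Step 7. Hydrogenation of the C2=C3 bond of the pyranone may accompany the hydrogenolysis, or the reaction may stall at a mono-benzyl ether. Fallback, setting out from 11 and returning at 12: non-reductive Lewis-acid debenzylation with BCl3 and pentamethylbenzene as cation scavenger (CH2Cl2, −78 °C, aqueous work-up), which cannot saturate the pyranone; no compound outside the list is made (F0).

**Further compounds**

F1 | step 6 | 2-acetyl-3,5-bis(benzyloxy)phenyl 6-bromohexanoate | CC(=O)c1c(OCc2ccccc2)cc(OCc2ccccc2)cc1OC(=O)CCCCCBr
F2 | step 6 | 1-[2,4-bis(benzyloxy)-6-hydroxyphenyl]-8-bromooctane-1,3-dione | BrCCCCCC(=O)CC(=O)c1c(O)cc(OCc2ccccc2)cc1OCc1ccccc1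
F3 | step 6 | 5,7-bis(benzyloxy)-2-(5-bromopentyl)-4H-chromen-4-one | BrCCCCCc1cc(=O)c2c(OCc3ccccc3)cc(OCc3ccccc3)cc2o1
F4 | step 6 | 9-octyl-9-borabicyclo[3.3.1]nonane | CCCCCCCCB1C2CCCC1CCC2
F0 | step 2 | none | none
F0 | step 7 | none | none
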